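**Plan**

- Numbering: ring C1 (methyl-bearing epoxide carbon), C2 (epoxide CH), C3 (CH2), C4 (CH bearing the chain), C5 (CH–O-angeloyl), C6 (CH–OAc); chain C7(=C14H2)–C8(O-angeloyl)–C9–C10/C11 (dimethyl epoxide).
- Retrosynthetic cuts, in order: the C10–C11 epoxide oxygen, the two angelate C–O bonds, C7–C8 (alkenyl iodide + 4-methylpent-3-enal), the C1–C2 epoxide oxygen, then C4–C7.
- Enabling feature: C7 on C4 and the oxygen on C5 are cis neighbours on the six-membered ring, so one silicon atom bonded to O5 and C7 completes a five-membered C7–Si–O–C5–C4 ring and can only bring C7 to the O5 face of C4.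
- Forward order: enzymatic cis-diol (C5, C6) on the carbocycle, silyl ether/acetate, oxasilolane ring by radical closure (opened again one step later), alkenyl iodide, ring epoxide, C5 angelate, chain joined at C7–C8, C8 angelate, side-chain epoxide.
- Stereochemistry: C5/C6 from toluene dioxygenase, C4 from the tether, C1/C2 from delivery by the C5 hydroxyl, C8 from the chiral ligand on chromium, C10 from the L-fructose-derived ketone catalyst; both Z-alkenes come from angelic acid.

Key step: step 4

**Remarks (assumptions)**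

- Silane 4 is taken as purchasable; where it is not stocked it is made from chlorodimethylvinylsilane by bromine addition and amine-induced loss of HBr.
- In step 1 iodine is assumed to outrank methyl in the enzyme pocket, so that 2 has the configuration of the iodobenzene-derived diol; its enantiomeric purity is to be checked and raised by recrystallisation before step 2.
- The ligand enantiomer written in step 9 is assumed to lead to the (8S) alcohol; if a trial shows the opposite sense, its mirror image is used.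

**Route**

Step 1
Reactants: 1 4-iodotoluene
Product: 2 (1S,2S)-3-iodo-6-methylcyclohexa-3,5-diene-1,2-diol
Conditions: whole cells of E. coli JM109(pDTG601) expressing toluene dioxygenase, IPTG, glucose, air, phosphate buffer pH 7.2, 30 °C; EtOAc extraction, recrystallisation
Reagents that add atoms: dioxygen, O=O
Why: Enzymatic arene cis-dihydroxylation (toluene dioxygenase), in which the larger substituent, iodine, should decide the binding orientation, so that both oxygen atoms enter syn at the two carbons between iodine and methyl with the facial sense known for iodobenzene, setting C5 and C6 of the target.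

Step 2
Reactants: 2 (1S,2S)-3-iodo-6-methylcyclohexa-3,5-diene-1,2-diol
Product: 3 (1R,2S)-3-methylcyclohexa-3,5-diene-1,2-diol
Conditions: H2 (1 atm, stopped after 1 equiv), Pd/C, NaOAc, MeOH, 0 °C
Reagents that add atoms: none
Why: Catalytic hydrogenolysis of the alkenyl C–I bond, which on palladium should be much faster than saturation of the diene when hydrogen uptake is limited, removes the directing iodine and leaves the enantiomer of the diol that toluene itself would give, while NaOAc takes up HI so that the acid-labile diol does not aromatise.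

Step 3
Reactants: 3 (1R,2S)-3-methylcyclohexa-3,5-diene-1,2-diol; 4 (1-bromoethenyl)chlorodimethylsilane
Product: 6 (1S,6R)-6-{[(1-bromoethenyl)dimethylsilyl]oxy}-2-methylcyclohexa-2,4-dien-1-yl acetate, via C5 monosilyl ether 5 (not isolated)
Conditions: 4 (1.0 equiv, slow addition), Et3N, CH2Cl2, −78 °C; then Ac2O, DMAP (cat.), −78 to 0 °C; rapid filtration through Et3N-deactivated silica
Reagents that add atoms: acetic anhydride, CC(=O)OC(C)=O
Why: Silylation of an alcohol with a chlorosilane followed by DMAP-catalysed acetylation in the same flask; the C5 hydroxyl (next to an unsubstituted vinylic CH) is more accessible than the C6 hydroxyl crowded by the C1 methyl group, so the silane should go to O5, and immediate acetylation of O6 avoids isolating the labile hydroxy silyl ether and leaves no time for silyl migration.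

Step 4
Reactants: 6 (1S,6R)-6-{[(1-bromoethenyl)dimethylsilyl]oxy}-2-methylcyclohexa-2,4-dien-1-yl acetate
Product: 7 (3aR,7S,7aR)-2,2,6-trimethyl-3-methylidene-2,3,3a,4,7,7a-hexahydro-1,2-benzoxasilol-7-yl acetate
Conditions: Bu3SnH (1.3 equiv) and AIBN (0.2 equiv) added over 4 h by syringe pump, degassed benzene (0.01 M), 80 °C; aq. KF work-up
Reagents that add atoms: none
Why: The tributylstannyl radical abstracts bromine from 6 to give a σ-type α-silylvinyl radical at C7, which adds to C4, the near end of the C4=C3–C2=C1 diene, forming the C4–C7 bond, and the resulting C3–C2–C1 allyl radical takes hydrogen from Bu3SnH to carry the chain. The closest known reaction type is the tin hydride mediated 5-exo cyclisation of (1-bromovinyl)silyl ethers of allylic alcohols. The oxasilolane ring (C7–Si–O–C5–C4) closes in the 5-exo-trig mode, and 6-endo attack at C3 is disfavoured because only attack at C4 gives an allyl-stabilised radical, which also suppresses the ring-expanding rearrangement known for cyclised vinyl radicals. The one new stereocentre, C4, is controlled by the tether, since a five-membered ring fused to the cyclohexene through the three-atom bridge from O5 can only be cis, so C7 arrives on the face of the C5–O bond set by the enzyme. The step needs ring closure before reduction of the vinyl radical, which slow stannane addition at high dilution should secure, and hydrogen transfer to C3 rather than C1, which the substrate favours because C1 is a tertiary centre shielded by its methyl group and the C6 acetate and because reduction at C3 leaves the more substituted C1=C2 alkene.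

Step 5
Reactants: 7 (3aR,7S,7aR)-2,2,6-trimethyl-3-methylidene-2,3,3a,4,7,7a-hexahydro-1,2-benzoxasilol-7-yl acetate
Product: 9 (1S,5R,6R)-6-hydroxy-5-(1-iodoethenyl)-2-methylcyclohex-2-en-1-yl acetate, via hexafluoroisopropoxysilyl ether 8 (not isolated)
Conditions: N-iodosuccinimide (1.2 equiv), 2,6-lutidine, (CF3)2CHOH, 0 °C, dark; aq. Na2S2O3; then THF/aq. citric acid, rt
Reagents that add atoms: N-iodosuccinimide, O=C1CCC(=O)N1I
Why: Iododesilylation of an alkenylsilane (electrophilic ipso substitution), in which iodonium formation at C7=C14 is followed by loss of silicon to the solvent to give the 2-iodoalk-1-ene without touching C4, after which mild acid hydrolyses the remaining Si–O bond; because O5 is still silylated and the medium is buffered and non-nucleophilic, the C1=C2 bond should have no productive path.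

Step 6
Reactants: 9 (1S,5R,6R)-6-hydroxy-5-(1-iodoethenyl)-2-methylcyclohex-2-en-1-yl acetate
Product: 10 (1S,2R,3R,4R,6S)-3-hydroxy-4-(1-iodoethenyl)-1-methyl-7-oxabicyclo[4.1.0]heptan-2-yl acetate
Conditions: VO(acac)2 (5 mol%), t-BuOOH (1.5 equiv, decane), CH2Cl2, 0 °C to rt
Reagents that add atoms: tert-butyl hydroperoxide, CC(C)(C)OO
Why: Vanadium-catalysed hydroxyl-directed epoxidation, in which the homoallylic C5 alkoxide (axial in the half-chair that keeps the C4 substituent equatorial) binds the vanadium alkylperoxide and delivers oxygen to C1=C2 on its own face, giving the epoxide cis to the C5 and C6 oxygens, while the electron-poor iodoalkene is not attacked.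

Step 7
Reactants: 10 (1S,2R,3R,4R,6S)-3-hydroxy-4-(1-iodoethenyl)-1-methyl-7-oxabicyclo[4.1.0]heptan-2-yl acetate
Product: 11 (1S,2R,3R,4R,6S)-2-(acetyloxy)-4-(1-iodoethenyl)-1-methyl-7-oxabicyclo[4.1.0]heptan-3-yl (2Z)-2-methylbut-2-enoate
Conditions: angelic acid, 2,4,6-trichlorobenzoyl chloride, Et3N, toluene, rt, 2 h; then 10, 80 °C; no DMAP
Reagents that add atoms: angelic acid [(2Z)-2-methylbut-2-enoic acid], C/C=C(/C)C(=O)O
Why: Yamaguchi esterification with the preformed mixed anhydride of angelic acid, run without a nucleophilic catalyst so that the Z double bond should not isomerise to the tiglate, and with amine base only so that no alkoxide forms next to the C6 acetate.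

Step 8
Reactants: 12 4-methylpent-3-en-1-ol
Product: 13 4-methylpent-3-enal
Conditions: Dess–Martin periodinane, pyridine, CH2Cl2, 0 °C; used at once as a cold solution
Reagents that add atoms: none
Why: Dess–Martin oxidation of a primary alcohol under buffered, non-basic conditions, which should keep the β,γ-double bond from moving into conjugation.

Step 9
Reactants: 11 (1S,2R,3R,4R,6S)-2-(acetyloxy)-4-(1-iodoethenyl)-1-methyl-7-oxabicyclo[4.1.0]heptan-3-yl (2Z)-2-methylbut-2-enoate; 13 4-methylpent-3-enal
Product: 14 (1S,2R,3R,4S,6S)-2-(acetyloxy)-4-[(3S)-3-hydroxy-6-methylhepta-1,5-dien-2-yl]-1-methyl-7-oxabicyclo[4.1.0]heptan-3-yl (2Z)-2-methylbut-2-enoate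
Conditions: CrCl2 (4 equiv), (R)-N-[2-(4-isopropyl-4,5-dihydro-1,3-oxazol-2-yl)-6-methylphenyl]methanesulfonamide (4.4 equiv), Et3N (4.4 equiv), THF, rt; then NiCl2 (0.1 equiv), 11, 13 (3 equiv), rt
Reagents that add atoms: none
Why: Asymmetric Nozaki–Hiyama–Kishi coupling, in which zerovalent nickel inserts into the C7–I bond, the alkenyl group passes to trivalent chromium and adds only to the aldehyde (esters and the epoxide are tolerated), and the chiral oxazoline sulfonamide on chromium directs the addition to the Re face of 13 to set (8S).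

Step 10
Reactants: 14 (1S,2R,3R,4S,6S)-2-(acetyloxy)-4-[(3S)-3-hydroxy-6-methylhepta-1,5-dien-2-yl]-1-methyl-7-oxabicyclo[4.1.0]heptan-3-yl (2Z)-2-methylbut-2-enoate
Product: 15 (1S,2R,3R,4S,6S)-2-(acetyloxy)-1-methyl-4-[(3S)-6-methyl-3-{[(2Z)-2-methylbut-2-enoyl]oxy}hepta-1,5-dien-2-yl]-7-oxabicyclo[4.1.0]heptan-3-yl (2Z)-2-methylbut-2-enoate
Conditions: angelic acid, 2,4,6-trichlorobenzoyl chloride, Et3N, toluene, rt; then 14, 60 °C; no DMAP
Reagents that add atoms: angelic acid [(2Z)-2-methylbut-2-enoic acid], C/C=C(/C)C(=O)O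
Why: Yamaguchi esterification of the secondary allylic C8 hydroxyl with retention at C8 (acyl transfer to oxygen), again without a nucleophilic catalyst to keep the Z geometry.

Step 11
Reactants: 15 (1S,2R,3R,4S,6S)-2-(acetyloxy)-1-methyl-4-[(3S)-6-methyl-3-{[(2Z)-2-methylbut-2-enoyl]oxy}hepta-1,5-dien-2-yl]-7-oxabicyclo[4.1.0]heptan-3-yl (2Z)-2-methylbut-2-enoate
Product: 16 (1S,2R,3R,4S,6S)-2-(acetyloxy)-4-[(3S)-4-[(2S)-3,3-dimethyloxiran-2-yl]-3-{[(2Z)-2-methylbut-2-enoyl]oxy}but-1-en-2-yl]-1-methyl-7-oxabicyclo[4.1.0]heptan-3-yl (2Z)-2-methylbut-2-enoate (CNP0316628.1)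
Conditions: 1,2:4,5-di-O-isopropylidene-β-L-erythro-hexo-2,3-diulo-2,6-pyranose (L-fructose-derived ketone, 0.3 equiv), KHSO5 (as 2KHSO5·KHSO4·K2SO4), K2CO3, Bu4NHSO4, MeCN/CH2(OMe)2/aq. Na2B4O7 buffer (pH 10.5), 0 °C
Reagents that add atoms: potassium peroxymonosulfate (KHSO5), [K+].[O-]S(=O)(=O)OO
Why: Shi epoxidation, in which the chiral dioxirane formed from the ketone attacks the only electron-rich trisubstituted alkene (C10=C11) through a spiro transition state, the L-fructose-derived catalyst being the enantiomer expected to give (10S), while the angelate and 1,1-disubstituted alkenes are too electron-poor or hindered to compete.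

**Compound list**

1 | 4-iodotoluene | Cc1ccc(I)cc1 | starting material
2 | (1S,2S)-3-iodo-6-methylcyclohexa-3,5-diene-1,2-diol | IC1=CC=C(C)[C@H](O)[C@@H]1O | intermediate
3 | (1R,2S)-3-methylcyclohexa-3,5-diene-1,2-diol | C1=CC=C(C)[C@H](O)[C@@H]1O | intermediate
4 | (1-bromoethenyl)chlorodimethylsilane | C[Si](C)(Cl)C(Br)=C | starting material
5 | (1S,6R)-6-{[(1-bromoethenyl)dimethylsilyl]oxy}-2-methylcyclohexa-2,4-dien-1-ol | C1=CC=C(C)[C@H](O)[C@@H]1O[Si](C)(C)C(Br)=C | intermediate (not isolated)
6 | (1S,6R)-6-{[(1-bromoethenyl)dimethylsilyl]oxy}-2-methylcyclohexa-2,4-dien-1-yl acetate | C1=CC=C(C)[C@H](OC(C)=O)[C@@H]1O[Si](C)(C)C(Br)=C | intermediate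
7 | (3aR,7S,7aR)-2,2,6-trimethyl-3-methylidene-2,3,3a,4,7,7a-hexahydro-1,2-benzoxasilol-7-yl acetate | C=C3[C@@H]1CC=C(C)[C@H](OC(C)=O)[C@@H]1O[Si]3(C)C | intermediate
8 | (1S,5R,6R)-6-{[dimethyl(1,1,1,3,3,3-hexafluoropropan-2-yloxy)silyl]oxy}-5-(1-iodoethenyl)-2-methylcyclohex-2-en-1-yl acetate | C=C(I)[C@@H]1CC=C(C)[C@H](OC(C)=O)[C@@H]1O[Si](C)(C)OC(C(F)(F)F)C(F)(F)F | intermediate (not isolated)
9 | (1S,5R,6R)-6-hydroxy-5-(1-iodoethenyl)-2-methylcyclohex-2-en-1-yl acetate | C=C(I)[C@@H]1CC=C(C)[C@H](OC(C)=O)[C@@H]1O | intermediate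
10 | (1S,2R,3R,4R,6S)-3-hydroxy-4-(1-iodoethenyl)-1-methyl-7-oxabicyclo[4.1.0]heptan-2-yl acetate | C=C(I)[C@@H]1C[C@@H]2O[C@]2(C)[C@H](OC(C)=O)[C@@H]1O | intermediate
11 | (1S,2R,3R,4R,6S)-2-(acetyloxy)-4-(1-iodoethenyl)-1-methyl-7-oxabicyclo[4.1.0]heptan-3-yl (2Z)-2-methylbut-2-enoate | C=C(I)[C@@H]1C[C@@H]2O[C@]2(C)[C@H](OC(C)=O)[C@@H]1OC(=O)/C(C)=C\C | intermediate
12 | 4-methylpent-3-en-1-ol | CC(C)=CCCO | starting material
13 | 4-methylpent-3-enal | CC(C)=CCC=O | intermediate
14 | (1S,2R,3R,4S,6S)-2-(acetyloxy)-4-[(3S)-3-hydroxy-6-methylhepta-1,5-dien-2-yl]-1-methyl-7-oxabicyclo[4.1.0]heptan-3-yl (2Z)-2-methylbut-2-enoate | C=C([C@H](CC=C(C)C)O)[C@@H]1C[C@@H]2O[C@]2(C)[C@H](OC(C)=O)[C@@H]1OC(=O)/C(C)=C\C | intermediate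
15 | (1S,2R,3R,4S,6S)-2-(acetyloxy)-1-methyl-4-[(3S)-6-methyl-3-{[(2Z)-2-methylbut-2-enoyl]oxy}hepta-1,5-dien-2-yl]-7-oxabicyclo[4.1.0]heptan-3-yl (2Z)-2-methylbut-2-enoate | C=C([C@H](CC=C(C)C)OC(=O)/C(C)=C\C)[C@@H]1C[C@@H]2O[C@]2(C)[C@H](OC(C)=O)[C@@H]1OC(=O)/C(C)=C\C | intermediate
16 | (1S,2R,3R,4S,6S)-2-(acetyloxy)-4-[(3S)-4-[(2S)-3,3-dimethyloxiran-2-yl]-3-{[(2Z)-2-methylbut-2-enoyl]oxy}but-1-en-2-yl]-1-methyl-7-oxabicyclo[4.1.0]heptan-3-yl (2Z)-2-methylbut-2-enoate | C=C([C@H](C[C@@H]1OC1(C)C)OC(=O)/C(C)=C\C)[C@@H]1C[C@@H]2O[C@]2(C)[C@H](OC(C)=O)[C@@H]1OC(=O)/C(C)=C\C | target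

**Count and risks**

Total steps: 11. Longest linear sequence: 10 (steps 1–7 and 9–11, from 4-iodotoluene); step 8 is a one-step side branch.

Steps most likely to fail:

1. Step 4 (radical ring closure). Possible failures are reduction of the vinyl radical before it cyclises, hydrogen transfer within the radical from C6–H, sluggish bromine abstraction that lets stannyl radicals consume the diene by hydrostannation, or hydrogen delivery to C1 instead of C3. Fallback, setting out from 3 and returning at 7: the same α-silylvinyl radical is reached by radical addition instead of halogen abstraction. Diol 3 is silylated at O5 with chloro(ethynyl)dimethylsilane (Et3N, CH2Cl2, −78 °C) to give (1S,6R)-6-{[ethynyl(dimethyl)silyl]oxy}-2-methylcyclohexa-2,4-dien-1-ol F1, which is acetylated in the same flask to (1S,6R)-6-{[ethynyl(dimethyl)silyl]oxy}-2-methylcyclohexa-2,4-dien-1-yl acetate F2. Bu3SnH/AIBN in benzene then adds a stannyl radical to the alkyne terminus, and the vinyl radical so formed closes the same oxasilolane ring onto C4 (hydrostannylative enyne cyclisation) to give (3aR,7S,7aR)-2,2,6-trimethyl-3-[(tributylstannyl)methylidene]-2,3,3a,4,7,7a-hexahydro-1,2-benzoxasilol-7-yl acetate F3. Protodestannylation with p-toluenesulfonic acid in CH2Cl2 at 0 °C, which is directed to the tin-bearing carbon by the β-effect of tin, gives 7.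

2. Step 5 (iododesilylation). Possible failures are attack of the iodinating agent on the C1=C2 bond with participation of the C6 acetate, or ionisation of the allylic acetate in the acidic fluorinated solvent. Fallback, setting out from 7 and returning at 14: the C–Si bond is oxidised instead of halogenated and C7 is activated as an enol triflate. Tamao–Fleming oxidation of 7 (H2O2, KF, KHCO3, THF/MeOH) gives (1S,5R,6R)-5-acetyl-6-hydroxy-2-methylcyclohex-2-en-1-yl acetate F4. Directed epoxidation as in step 6 gives (1S,2R,3R,4R,6S)-4-acetyl-3-hydroxy-1-methyl-7-oxabicyclo[4.1.0]heptan-2-yl acetate F5, and angeloylation as in step 7 gives (1S,2R,3R,4R,6S)-4-acetyl-2-(acetyloxy)-1-methyl-7-oxabicyclo[4.1.0]heptan-3-yl (2Z)-2-methylbut-2-enoate F6. Kinetic deprotonation of the methyl ketone with KN(SiMe3)2 in the presence of PhNTf2 (THF, −78 °C) gives (1S,2R,3R,4R,6S)-2-(acetyloxy)-1-methyl-4-{1-[(trifluoromethanesulfonyl)oxy]ethenyl}-7-oxabicyclo[4.1.0]heptan-3-yl (2Z)-2-methylbut-2-enoate F7. F7 is coupled with 13 under the CrCl2/NiCl2 conditions of step 9 to give 14.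

3. Step 7 (angeloylation of the C5 hydroxyl). Possible failures are stalled acylation of the crowded axial hydroxyl, migration of the acetyl group from O6 to O5 under heat and amine, or isomerisation of the Z-alkene to the tiglate. Fallback, setting out from 10 and returning at 11: the Z-alkene is built on the substrate instead of being transferred. Alcohol 10 is esterified with 2-[bis(2,2,2-trifluoroethoxy)phosphoryl]propanoic acid (DCC, CH2Cl2, 0 °C, an acylation that can proceed through a reactive phosphonoketene) to give (1S,2R,3R,4R,6S)-2-(acetyloxy)-4-(1-iodoethenyl)-1-methyl-7-oxabicyclo[4.1.0]heptan-3-yl 2-[bis(2,2,2-trifluoroethoxy)phosphoryl]propanoate F8. Still–Gennari olefination of F8 with acetaldehyde (KN(SiMe3)2, 18-crown-6, THF, −78 °C) should give the Z-configured 2-methylbut-2-enoate 11.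

**Further compounds**

F1 | step 4 | (1S,6R)-6-{[ethynyl(dimethyl)silyl]oxy}-2-methylcyclohexa-2,4-dien-1-ol | C1=CC=C(C)[C@H](O)[C@@H]1O[Si](C)(C)C#C
F2 | step 4 | (1S,6R)-6-{[ethynyl(dimethyl)silyl]oxy}-2-methylcyclohexa-2,4-dien-1-yl acetate | C1=CC=C(C)[C@H](OC(C)=O)[C@@H]1O[Si](C)(C)C#C
F3 | step 4 | (3aR,7S,7aR)-2,2,6-trimethyl-3-[(tributylstannyl)methylidene]-2,3,3a,4,7,7a-hexahydro-1,2-benzoxasilol-7-yl acetate (E/Z mixture) | CCCC[Sn](CCCC)(CCCC)C=C3[C@@H]1CC=C(C)[C@H](OC(C)=O)[C@@H]1O[Si]3(C)C
F4 | step 5 | (1S,5R,6R)-5-acetyl-6-hydroxy-2-methylcyclohex-2-en-1-yl acetate | CC(=O)[C@@H]1CC=C(C)[C@H](OC(C)=O)[C@@H]1O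
F5 | step 5 | (1S,2R,3R,4R,6S)-4-acetyl-3-hydroxy-1-methyl-7-oxabicyclo[4.1.0]heptan-2-yl acetate | CC(=O)[C@@H]1C[C@@H]2O[C@]2(C)[C@H](OC(C)=O)[C@@H]1O
F6 | step 5 | (1S,2R,3R,4R,6S)-4-acetyl-2-(acetyloxy)-1-methyl-7-oxabicyclo[4.1.0]heptan-3-yl (2Z)-2-methylbut-2-enoate | CC(=O)[C@@H]1C[C@@H]2O[C@]2(C)[C@H](OC(C)=O)[C@@H]1OC(=O)/C(C)=C\C
F7 | step 5 | (1S,2R,3R,4R,6S)-2-(acetyloxy)-1-methyl-4-{1-[(trifluoromethanesulfonyl)oxy]ethenyl}-7-oxabicyclo[4.1.0]heptan-3-yl (2Z)-2-methylbut-2-enoate | C=C(OS(=O)(=O)C(F)(F)F)[C@@H]1C[C@@H]2O[C@]2(C)[C@H](OC(C)=O)[C@@H]1OC(=O)/C(C)=C\C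
F8 | step 7 | (1S,2R,3R,4R,6S)-2-(acetyloxy)-4-(1-iodoethenyl)-1-methyl-7-oxabicyclo[4.1.0]heptan-3-yl 2-[bis(2,2,2-trifluoroethoxy)phosphoryl]propanoate (both epimers at the phosphonate carbon) | C=C(I)[C@@H]1C[C@@H]2O[C@]2(C)[C@H](OC(C)=O)[C@@H]1OC(=O)C(C)P(=O)(OCC(F)(F)F)OCC(F)(F)F
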